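The cyclohexane ring (C6–C11) is cut across C6–C11 and C9–C10. This leads to a linalool-derived triene ether, whose (E)-1-alkyl-2-methyl diene holds C6–C9 and whose C3 carbinol comes from the chiral pool, and to (E)-3-bromo-2-methylpropenal (C10–C12). One catalyst-controlled, formyl-exo [4+2] cycloaddition closes the ring and sets C6, C11 and C10 together. It exploits the fact that the C5 chain, the C11 methyl group and the C10 bromine share one face of the ring, so the neopentyl C10–Br bond is carried in by the enal geometry. The remaining C7=C8 alkene later gives the C7 carbinol, and C12 is extended to the side chain.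

Key step: step 5

Atom labels: the vinyl group is C1=C2 and the acyclic carbinol is C3. C4 and C5 are the two methylene groups. The ring runs C6 (CH), C7 (C(CH3)OH), C8, C9, C10 (CHBr), C11 (quaternary). The side chain is C12H2–C13H=C14H–C15(CH3)2OH.

Stereochemical bookkeeping: in 21 the C5 chain, C7–CH3, C10–Br and C11–CH3 lie on one ring face, and C7–OH and C12 lie on the other. The ring descriptors are 1S,2S,3S,4S and the chain carbinol is 3S. Enal (E)-9 has Br cis to CH3. Formyl-exo addition to the (E)-diene puts chain, CH3 and Br on one face, which is the relative configuration required.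

Assumption: (S)-(+)-linalool is taken as a commercial chiral-pool alcohol of high enantiomeric purity. Material of lower purity would be upgraded before use, because C3 is never touched again.

Step 1
Reactants: 1 (S)-(+)-linalool
Product: 2 (3S)-3,7-dimethyl-3-(triethylsilyloxy)octa-1,6-diene
Conditions: TESOTf (1.2 equiv), 2,6-lutidine (1.5 equiv), CH2Cl2, −78 → 0 °C
Reagents that add atoms: triethylsilyl trifluoromethanesulfonate, CC[Si](CC)(CC)OS(=O)(=O)C(F)(F)F
Why: Silylation of a hindered tertiary alcohol with a silyl triflate and a hindered pyridine base is routine, leaves the C3–O bond and hence the S configuration untouched, and gives an ether bulky enough to stay off the boron Lewis acid of step 5 yet removable by fluoride at the end.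

Step 2
Reactants: 2 (3S)-3,7-dimethyl-3-(triethylsilyloxy)octa-1,6-diene
Product: 4 (2E,6S)-2,6-dimethyl-6-(triethylsilyloxy)octa-2,7-dienal, via allylic alcohol 3 (not isolated)
Conditions: SeO2 (0.2 equiv), t-BuOOH (2.5 equiv), CH2Cl2, 0 °C → rt; crude material, then activated MnO2 (15 equiv), CH2Cl2, rt
Reagents that add atoms: tert-butyl hydroperoxide, CC(C)(C)OO (terminal source of the new oxygen, passed on through SeO2, O=[Se]=O)
Why: Riley allylic oxidation (ene reaction followed by [2,3]-sigmatropic shift) attacks the trisubstituted alkene at the methyl group trans to the chain, which fixes the E geometry, the vinyl group having no allylic hydrogen, and MnO2 then converges the alcohol and enal mixture on the enal without touching C3.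

Step 3
Reactants: 4 (2E,6S)-2,6-dimethyl-6-(triethylsilyloxy)octa-2,7-dienal; 5 methyltriphenylphosphonium bromide
Product: 6 (3S,6E)-3,7-dimethyl-3-(triethylsilyloxy)nona-1,6,8-triene
Conditions: 5 (1.4 equiv), n-BuLi (1.3 equiv), THF, 0 °C; then 4, −78 °C → rt
Reagents that add atoms: methyltriphenylphosphonium bromide 5, C[P+](c1ccccc1)(c1ccccc1)c1ccccc1.[Br-]
Why: Wittig methylenation of an enal with the unstabilised ylide is fast at low temperature and leaves the C6=C7 geometry unchanged, so the diene is obtained as the E isomer that step 5 needs.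

Step 4
Reactants: 7 methacrolein
Product: 9 (E)-3-bromo-2-methylprop-2-enal, via dibromide 8 (not isolated)
Conditions: Br2 (1.0 equiv), CH2Cl2, −78 → 0 °C; then Et3N (1.2 equiv), 0 °C → rt; distillation
Reagents that add atoms: bromine, BrBr
Why: Electrophilic bromine addition followed by amine-induced E2 loss of HBr (tertiary α-bromide leaving, the more acidic CH2Br hydrogen removed) gives the conjugated β-bromo enal, and the E isomer with bromine anti to the formyl group and cis to the methyl group is the more stable one, towards which reversible conjugate addition of bromide or amine equilibrates the mixture.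

Step 5
Reactants: 6 (3S,6E)-3,7-dimethyl-3-(triethylsilyloxy)nona-1,6,8-triene; 9 (E)-3-bromo-2-methylprop-2-enal
Product: 10 (1R,2R,6S)-6-bromo-1,3-dimethyl-2-[(3S)-3-methyl-3-(triethylsilyloxy)pent-4-en-1-yl]cyclohex-3-ene-1-carbaldehyde
Conditions: (3aR)-1-(2-methylphenyl)-3,3-diphenyltetrahydro-1H,3H-pyrrolo[1,2-c][1,3,2]oxazaborole (C24H24BNO, 20 mol %) + HN(SO2CF3)2 (18 mol %), CH2Cl2, −78 °C; 9 (2 equiv), then 6 added slowly, −78 → −20 °C
Reagents that add atoms: none
Why: Proposed new method: the boron-bound s-trans enal and the s-cis diene should combine in a concerted but asynchronous [4+2] cycloaddition in which the unsubstituted terminus C9 bonds to the β-carbon C10 ahead of C6–C11; the closest known reaction type is the oxazaborolidinium-catalysed enantioselective Diels–Alder reaction of α-substituted enals, which has not been shown to be formyl-exo selective for a β-bromo enal and an acyclic diene. The cyclohexene C6–C7–C8–C9–C10–C11 is closed by this intermolecular suprafacial cycloaddition, both σ-bonds forming in one event and C7=C8 remaining. C10 and C11 are fixed relative to each other by the E geometry of 9 (Br cis to CH3), C6 is fixed relative to them by the E geometry of C6=C7 together with the formyl-exo topology, and the absolute sense comes from the catalyst, whose phenyl ring covers one enal face so that, on the usual formyl C–H···O binding model, the R catalyst leaves the C11-Re/C10-Si face open (the S antipode is equally available if a calibration run shows the opposite sense, and C3 is too remote to matter). Exo selectivity is needed and is secured by the C7 methyl group, which in the endo mode would run into the B-aryl group and the bound carbonyl, whereas in the exo mode only CH3 and Br lie under the diene. Regioselectivity (C6 to C11) is needed and is secured by the C6 alkyl substituent, which makes C9 the more nucleophilic and least hindered terminus for the leading bond. C11 carries no hydrogen, so the β-bromo aldehyde cannot lose HBr, and the hindered C3 silyl ether and the isolated vinyl group are spectators.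

Step 6
Reactants: 10 Diels–Alder adduct; 11 (methoxymethyl)triphenylphosphonium chloride
Product: 12 (4S,5R,6R)-4-bromo-5-(2-methoxyethenyl)-1,5-dimethyl-6-[(3S)-3-methyl-3-(triethylsilyloxy)pent-4-en-1-yl]cyclohex-1-ene (E/Z mixture at C12=C13)
Conditions: 11 (1.6 equiv), NaN(SiMe3)2 (1.5 equiv), THF, 0 °C; then 10, −78 → 0 °C
Reagents that add atoms: (methoxymethyl)triphenylphosphonium chloride 11, COC[P+](c1ccccc1)(c1ccccc1)c1ccccc1.[Cl-]
Why: Wittig olefination with the small, unstabilised methoxymethylene ylide adds to the neopentyl aldehyde at low temperature much faster than the ylide can act as a base on the secondary bromide, C11 carries no hydrogen so nothing can epimerise or eliminate towards the carbonyl group, and the E/Z mixture is of no consequence.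

Step 7
Reactants: 12 enol ether
Product: 13 2-[(1S,2R,6S)-6-bromo-1,3-dimethyl-2-[(3S)-3-methyl-3-(triethylsilyloxy)pent-4-en-1-yl]cyclohex-3-en-1-yl]acetaldehyde
Conditions: p-TsOH·H2O (10 mol %), THF/H2O (5:1), 0 °C → rt; NaHCO3 quench
Reagents that add atoms: water, O
Why: Acid-catalysed enol ether hydrolysis (rate-determining protonation at C12, then collapse of the hemiacetal) needs only catalytic sulfonic acid in wet THF, conditions that the hindered tertiary silyl ether and the ring alkene should survive, and any material that loses the silyl group still converges on 21 because all later steps tolerate a free C3 hydroxyl group.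

Step 8
Reactants: 13 homologated aldehyde; 14 ethyl (triphenylphosphoranylidene)acetate
Product: 15 ethyl (2E)-4-[(1S,2R,6S)-6-bromo-1,3-dimethyl-2-[(3S)-3-methyl-3-(triethylsilyloxy)pent-4-en-1-yl]cyclohex-3-en-1-yl]but-2-enoate
Conditions: 14 (1.5 equiv), CH2Cl2, rt
Reagents that add atoms: ethyl (triphenylphosphoranylidene)acetate 14, CCOC(=O)C=P(c1ccccc1)(c1ccccc1)c1ccccc1
Why: Wittig reaction of an unhindered aliphatic aldehyde with a stabilised ester ylide runs under neutral conditions, which spares the bromide, and is reliably E-selective, which sets the C13=C14 geometry.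

Step 9
Reactants: 15 enoate
Product: 16 ethyl (2E)-4-[(1R,2S,3S,4S,6S)-4-bromo-1,3-dimethyl-2-[(3S)-3-methyl-3-(triethylsilyloxy)pent-4-en-1-yl]-7-oxabicyclo[4.1.0]heptan-3-yl]but-2-enoate (epoxide oxygen cis to C12)
Conditions: mCPBA (1.05 equiv), CH2Cl2, −20 → 0 °C
Reagents that add atoms: 3-chloroperoxybenzoic acid, O=C(OO)c1cccc(Cl)c1
Why: Prilezhaev epoxidation is governed by alkene nucleophilicity, so the trisubstituted C7=C8 bond reacts ahead of the electron-poor enoate and the monosubstituted vinyl group next to the silyloxy carbon, and because the C5 chain, the C11 methyl group and the C10 bromine all stand on one ring face the peracid should approach in either half-chair from the opposite face, that of C12, which sets C7 (R) and C8 (S) with oxygen cis to C12.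

Step 10
Reactants: 16 epoxy enoate; 17 methyllithium
Product: 19 (3E)-5-[(1R,2S,3S,4S,6S)-4-bromo-1,3-dimethyl-2-[(3S)-3-methyl-3-(triethylsilyloxy)pent-4-en-1-yl]-7-oxabicyclo[4.1.0]heptan-3-yl]-2-methylpent-3-en-2-ol, via methyl enone 18 (not isolated)
Conditions: MeLi (3 equiv), Et2O/THF, −78 °C; aqueous quench at −78 °C
Reagents that add atoms: methyllithium 17, [Li]C
Why: Double 1,2-addition of methyllithium to an ester passes through the methyl enone and stops at the tertiary alkoxide, is faster at −78 °C than conjugate addition, epoxide opening, halogen–lithium exchange or E2 attack on the hindered bromide, creates no stereocentre and leaves the E alkene in place.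

Step 11
Reactants: 19 epoxy alcohol
Product: 20 (1S,2S,3S,4S)-4-bromo-3-[(2E)-4-hydroxy-4-methylpent-2-en-1-yl]-1,3-dimethyl-2-[(3S)-3-methyl-3-(triethylsilyloxy)pent-4-en-1-yl]cyclohexan-1-ol
Conditions: LiBHEt3 (4 equiv), THF, 0 °C → rt; aqueous quench
Reagents that add atoms: none
Why: Nucleophilic hydride opening of a trisubstituted epoxide by LiBHEt3 is an SN2 process at the less substituted carbon C8, so the C7–O bond and its configuration are kept (descriptor now S) and C8 becomes a methylene group, while the C10–Br bond, being secondary, neopentyl and flanked by the quaternary C11, is displaced far more slowly.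

Step 12
Reactants: 20 C3 silyl ether of the target
Product: 21 (1S,2S,3S,4S)-4-bromo-3-[(2E)-4-hydroxy-4-methylpent-2-en-1-yl]-2-[(3S)-3-hydroxy-3-methylpent-4-en-1-yl]-1,3-dimethylcyclohexan-1-ol (CNP0193074.2)
Conditions: Bu4NF/AcOH (1:1, 2 equiv), THF, 0 °C → rt
Reagents that add atoms: none
Why: Fluoride-induced cleavage of a triethylsilyl ether is driven by the Si–F bond, and buffering with acetic acid keeps the medium free of alkoxide so that neither elimination of HBr nor closure of the C7 oxygen onto C10 nor ionisation of the two allylic tertiary carbinols can set in and no stereocentre is touched.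

Compound list
1 | (S)-(+)-linalool | C=C[C@@](C)(O)CCC=C(C)C | starting material
2 | (3S)-3,7-dimethyl-3-(triethylsilyloxy)octa-1,6-diene | C=C[C@@](C)(O[Si](CC)(CC)CC)CCC=C(C)C | intermediate
3 | (2E,6S)-2,6-dimethyl-6-(triethylsilyloxy)octa-2,7-dien-1-ol | C=C[C@@](C)(O[Si](CC)(CC)CC)CC/C=C(C)/CO | intermediate
4 | (2E,6S)-2,6-dimethyl-6-(triethylsilyloxy)octa-2,7-dienal | C=C[C@@](C)(O[Si](CC)(CC)CC)CC/C=C(C)/C=O | intermediate
5 | methyltriphenylphosphonium bromide | C[P+](c1ccccc1)(c1ccccc1)c1ccccc1.[Br-] | starting material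
6 | (3S,6E)-3,7-dimethyl-3-(triethylsilyloxy)nona-1,6,8-triene | C=C[C@@](C)(O[Si](CC)(CC)CC)CC/C=C(C)/C=C | intermediate
7 | methacrolein | C=C(C)C=O | starting material
8 | 2,3-dibromo-2-methylpropanal (racemic) | O=CC(C)(Br)CBr | intermediate
9 | (E)-3-bromo-2-methylprop-2-enal | Br/C=C(C)/C=O | intermediate
10 | (1R,2R,6S)-6-bromo-1,3-dimethyl-2-[(3S)-3-methyl-3-(triethylsilyloxy)pent-4-en-1-yl]cyclohex-3-ene-1-carbaldehyde | C=C[C@@](C)(O[Si](CC)(CC)CC)CC[C@H]1[C@](C)(C=O)[C@@H](Br)CC=C1C | intermediate
11 | (methoxymethyl)triphenylphosphonium chloride | COC[P+](c1ccccc1)(c1ccccc1)c1ccccc1.[Cl-] | starting material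
12 | (4S,5R,6R)-4-bromo-5-(2-methoxyethenyl)-1,5-dimethyl-6-[(3S)-3-methyl-3-(triethylsilyloxy)pent-4-en-1-yl]cyclohex-1-ene, E/Z mixture | C=C[C@@](C)(O[Si](CC)(CC)CC)CC[C@H]1[C@](C)(C=COC)[C@@H](Br)CC=C1C | intermediate
13 | 2-[(1S,2R,6S)-6-bromo-1,3-dimethyl-2-[(3S)-3-methyl-3-(triethylsilyloxy)pent-4-en-1-yl]cyclohex-3-en-1-yl]acetaldehyde | C=C[C@@](C)(O[Si](CC)(CC)CC)CC[C@H]1[C@](C)(CC=O)[C@@H](Br)CC=C1C | intermediate
14 | ethyl (triphenylphosphoranylidene)acetate | CCOC(=O)C=P(c1ccccc1)(c1ccccc1)c1ccccc1 | starting material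
15 | ethyl (2E)-4-[(1S,2R,6S)-6-bromo-1,3-dimethyl-2-[(3S)-3-methyl-3-(triethylsilyloxy)pent-4-en-1-yl]cyclohex-3-en-1-yl]but-2-enoate | C=C[C@@](C)(O[Si](CC)(CC)CC)CC[C@H]1[C@](C)(C/C=C/C(=O)OCC)[C@@H](Br)CC=C1C | intermediate
16 | ethyl (2E)-4-[(1R,2S,3S,4S,6S)-4-bromo-1,3-dimethyl-2-[(3S)-3-methyl-3-(triethylsilyloxy)pent-4-en-1-yl]-7-oxabicyclo[4.1.0]heptan-3-yl]but-2-enoate | C=C[C@@](C)(O[Si](CC)(CC)CC)CC[C@H]1[C@](C)(C/C=C/C(=O)OCC)[C@@H](Br)C[C@@H]2O[C@]12C | intermediate
17 | methyllithium | [Li]C | starting material
18 | (3E)-5-[(1R,2S,3S,4S,6S)-4-bromo-1,3-dimethyl-2-[(3S)-3-methyl-3-(triethylsilyloxy)pent-4-en-1-yl]-7-oxabicyclo[4.1.0]heptan-3-yl]pent-3-en-2-one | C=C[C@@](C)(O[Si](CC)(CC)CC)CC[C@H]1[C@](C)(C/C=C/C(C)=O)[C@@H](Br)C[C@@H]2O[C@]12C | intermediate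
19 | (3E)-5-[(1R,2S,3S,4S,6S)-4-bromo-1,3-dimethyl-2-[(3S)-3-methyl-3-(triethylsilyloxy)pent-4-en-1-yl]-7-oxabicyclo[4.1.0]heptan-3-yl]-2-methylpent-3-en-2-ol | C=C[C@@](C)(O[Si](CC)(CC)CC)CC[C@H]1[C@](C)(C/C=C/C(C)(C)O)[C@@H](Br)C[C@@H]2O[C@]12C | intermediate
20 | (1S,2S,3S,4S)-4-bromo-3-[(2E)-4-hydroxy-4-methylpent-2-en-1-yl]-1,3-dimethyl-2-[(3S)-3-methyl-3-(triethylsilyloxy)pent-4-en-1-yl]cyclohexan-1-ol | C=C[C@@](C)(O[Si](CC)(CC)CC)CC[C@H]1[C@](C)(C/C=C/C(C)(C)O)[C@@H](Br)CC[C@]1(C)O | intermediate
21 | (1S,2S,3S,4S)-4-bromo-3-[(2E)-4-hydroxy-4-methylpent-2-en-1-yl]-2-[(3S)-3-hydroxy-3-methylpent-4-en-1-yl]-1,3-dimethylcyclohexan-1-ol | C=C[C@@](C)(O)CC[C@H]1[C@](C)(C/C=C/C(C)(C)O)[C@@H](Br)CC[C@]1(C)O | target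

Total step count: 12 (three steps to the diene, one to the dienophile, the cycloaddition, seven steps to the target).
Longest linear sequence: 11 steps (1 → 2 → 4 → 6 → 10 → 12 → 13 → 15 → 16 → 19 → 20 → 21).

Steps most likely to fail

Step 5.
- What may go wrong: leakage into the formyl-endo mode, or pairing of C6 with C10 instead of C11. A stepwise course could expel bromide from the boron enolate. The acid could ionise the allylic silyl ether or oligomerise the diene.
- Fallback (sets out from 6 and 9, comes back at 10): catalyst control of the absolute sense is given up. The cycloaddition is run with the bulky achiral borane B(C6F5)3 in CH2Cl2 at low temperature. Exo-selective Diels–Alder reactions of enals with acyclic dienes are documented for this Lewis acid.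
- Both enal faces then react, so 10 should be accompanied in comparable amount by the exo adduct of opposite ring configuration F1. Because C3 is fixed, the two are diastereomers rather than enantiomers. They are separated by preparative chromatography, and the route continues from 10.

Step 9.
- What may go wrong: the peracid may not distinguish the two ring faces well enough, which would erode the C7 configuration.
- Fallback (sets out from 13, comes back at 16): the oxygen is tied to the C12 face before it is delivered. Pinnick oxidation of 13 (NaClO2, NaH2PO4, 2-methyl-2-butene, t-BuOH/H2O) gives the acid F2.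
- N-Iodosuccinimide in CH2Cl2 then closes the δ-iodolactone F3. This is a 6-exo, Markovnikov attack of the carboxyl oxygen on C7, anti to iodine at C8. An iodide-free iodonium source is chosen because the lactone holds the C5 chain, bromine and iodine syn-axial and would revert under reversible conditions.
- K2CO3 in MeOH opens the lactone, and the C7 alkoxide displaces the anti iodide. This gives the epoxy ester F4, with the epoxide necessarily on the C12 face.
- i-Bu2AlH at −78 °C gives the epoxy aldehyde F5, and Wittig reaction with 14 returns to 16.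

Step 11.
- What may go wrong: hydride delivery to C8 from the crowded face may be slow. It needs either a ring flip that puts the C5 chain and bromine axial or a twist-boat opening. On long exposure bromine may be lost by hydride substitution, or the C7 alkoxide may close onto C10.
- Fallback (sets out from 13, comes back at 20): no epoxide is made. Compound 13 is taken to the acid F2 and the δ-iodolactone F3 as described above.
- Radical deiodination follows (Bu3SnH, 1 equiv, Et3B/air, toluene, −78 °C). Iodine abstraction is much faster than bromine abstraction and relieves the syn-axial strain, so this should give the δ-lactone F6.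
- i-Bu2AlH at −78 °C gives the lactol F7. Wittig reaction of its open form with 14 under neutral conditions gives the hydroxy enoate F8. Excess 17 at −78 °C then converts F8 into 20.

Further compounds
F1 | step 5 | (1S,2S,6R)-6-bromo-1,3-dimethyl-2-[(3S)-3-methyl-3-(triethylsilyloxy)pent-4-en-1-yl]cyclohex-3-ene-1-carbaldehyde | C=C[C@@](C)(O[Si](CC)(CC)CC)CC[C@@H]1[C@@](C)(C=O)[C@H](Br)CC=C1C
F2 | step 9 | 2-[(1S,2R,6S)-6-bromo-1,3-dimethyl-2-[(3S)-3-methyl-3-(triethylsilyloxy)pent-4-en-1-yl]cyclohex-3-en-1-yl]acetic acid | C=C[C@@](C)(O[Si](CC)(CC)CC)CC[C@H]1[C@](C)(CC(=O)O)[C@@H](Br)CC=C1C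
F3 | step 9 | (1R,5S,6S,8R,9S)-6-bromo-8-iodo-1,5-dimethyl-9-[(3S)-3-methyl-3-(triethylsilyloxy)pent-4-en-1-yl]-2-oxabicyclo[3.3.1]nonan-3-one | C=C[C@@](C)(O[Si](CC)(CC)CC)CC[C@H]1[C@@]2(C)[C@@H](Br)C[C@@H](I)[C@]1(C)OC(=O)C2
F4 | step 9 | methyl 2-[(1R,2S,3S,4S,6S)-4-bromo-1,3-dimethyl-2-[(3S)-3-methyl-3-(triethylsilyloxy)pent-4-en-1-yl]-7-oxabicyclo[4.1.0]heptan-3-yl]acetate | C=C[C@@](C)(O[Si](CC)(CC)CC)CC[C@H]1[C@](C)(CC(=O)OC)[C@@H](Br)C[C@@H]2O[C@]12C
F5 | step 9 | 2-[(1R,2S,3S,4S,6S)-4-bromo-1,3-dimethyl-2-[(3S)-3-methyl-3-(triethylsilyloxy)pent-4-en-1-yl]-7-oxabicyclo[4.1.0]heptan-3-yl]acetaldehyde | C=C[C@@](C)(O[Si](CC)(CC)CC)CC[C@H]1[C@](C)(CC=O)[C@@H](Br)C[C@@H]2O[C@]12C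
F6 | step 11 | (1S,5S,6S,9S)-6-bromo-1,5-dimethyl-9-[(3S)-3-methyl-3-(triethylsilyloxy)pent-4-en-1-yl]-2-oxabicyclo[3.3.1]nonan-3-one | C=C[C@@](C)(O[Si](CC)(CC)CC)CC[C@H]1[C@@]2(C)[C@@H](Br)CC[C@]1(C)OC(=O)C2
F7 | step 11 | (1S,5S,6S,9S)-6-bromo-1,5-dimethyl-9-[(3S)-3-methyl-3-(triethylsilyloxy)pent-4-en-1-yl]-2-oxabicyclo[3.3.1]nonan-3-ol, anomer mixture | C=C[C@@](C)(O[Si](CC)(CC)CC)CC[C@H]1[C@@]2(C)[C@@H](Br)CC[C@]1(C)OC(O)C2
F8 | step 11 | ethyl (2E)-4-[(1S,2S,3S,6S)-6-bromo-3-hydroxy-1,3-dimethyl-2-[(3S)-3-methyl-3-(triethylsilyloxy)pent-4-en-1-yl]cyclohexyl]but-2-enoate | C=C[C@@](C)(O[Si](CC)(CC)CC)CC[C@H]1[C@](C)(C/C=C/C(=O)OCC)[C@@H](Br)CC[C@]1(C)O
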